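Target cannot exceed the coupling partner charged, the limiting reagent, one target per coupling partner: 0.200 M, or 50.0% of the starting material.

    coupling partner + free catalyst → catalyst intermediate A (k1 = 24000 /M/h)
    starting material + catalyst intermediate A ⇌ catalyst intermediate B (K2 = 1.8 /M, k2 = 330 /M/h)
    catalyst intermediate B ⇌ catalyst intermediate C (K3 = 0.13, k3 = 28 /h)
    catalyst intermediate C → free catalyst + target (k4 = 1800 /h)
    coupling partner + catalyst intermediate C → spent catalyst (k5 = 0.11 /M/h)
    starting material + target → side product (k6 = 0.24 /M/h)

| flask | starting material | coupling partner | free catalyst | time |
|---|---|---|---|---|
| theta | 0.40 M | 0.500 equiv | 0.2 mol% | 12 h |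
| alpha | 0.40 M | 0.500 equiv | 0.6 mol% | 12 h |
| delta | 0.40 M | 0.500 equiv | 2 mol% | 12 h |
| epsilon | 0.40 M | 0.500 equiv | 5 mol% | 12 h |

- amount of target at the end, in percent of the starting material charged for theta, alpha, delta, epsilon, in this order
- the shape of the row from first to last (rises, then falls / falls, then rises / falls all the way / hardly changes / rises all the way)

- percent here means starting material units held: one side product counts as two
- "hardly changes" means that all values lie within two and a half points (for a concentration: within two and a half percent of the largest)
- run time (theta): 12 h

Two extreme flasks can be solved by hand. In the fast extreme the catalyst turns the coupling partner into target at the first moment, which leaves [starting material] = [target] = 0.200 M. The side reaction then works on equal concentrations, so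

1/[target] = 1/0.200 M + 0.24 /M/h · 12 h, which leaves 31.7% of the charge.

In the slow extreme the side reaction is ignored and target grows at the steady turnover of the catalyst, which rests as catalyst intermediates A and B (its resting state). Catalyst intermediate C goes forward with probability 0.893, so

catalyst intermediate B leaves the round at 25.0 /h,
[catalyst intermediate B]/[catalyst intermediate A] = 1.58 /M · [starting material],
turnover per catalyst = 39.6 /M/h · [starting material] / (1 + 1.58 /M · [starting material]).

As charged this is 9.70 /h, which gives theta 23.3% in 12 h with no loss.

A real flask has the turnover of the one picture and the loss of the other at once, so neither figure bounds theta from below. To weigh the two, divide one rate by the other, and time drops out. Making over loss equals level / [target], where the balance level, 20.2% for theta as charged, is the target, as a share of the charge, at which making equals loss: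

level = loading · 39.6 /M/h / (0.24 /M/h · (1 + 1.58 /M · [starting material])).

Theta's level is lower than the fast figure, so theta should end low. Alpha's level, 60.6%, is higher than the ceiling. Its coupling partner needs at least about 8.59 h at the charged turnover, less than 12 h, and epsilon's needs about 1.03 h. Alpha's target is therefore younger than epsilon's and should stand higher, with epsilon near the fast figure. This reckoning commits to the shape, in which the row rises, then falls, but gives no figure for alpha.

The forecast goes further, stepping by hand to 13.4%, 35.2%, 32.6% and 32.1%, so that the row rises, then falls; in its words, “The side reaction matters”.

The flasks give 13.4%, 35.5%, 32.7% and 32.1%, and the row rises, then falls, turning at 0.6 mol%, the shape of the forecast. In theta at 5.62 h, target is made 2.58 times faster than it is used up, and at 6.00 h the balance level, taken with 86.4% of the starting material standing, is 21.3% against 8.58% of target. In alpha at 6.00 h, with 63.5% of the starting material standing, the level is 70.6% against 24.3% of target.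

The numbers of this flask are assumed, and the outcome is calculated.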